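**Retrosynthetic overview**
1. Last cut: the aryl C5–acetyl bond. It is made by acid-free, magnesium-templated C-acylation of the geranyl ether at the only ring C–H left.
2. Next: the O–geranyl bond, made by Mitsunobu etherification of the 4-OH. This is done while the 2-methylbutanoyl ketone is the only carbonyl, so "para to C=O" singles out one hydroxyl.
3. Key cut: the Cα–CH2CH3 bond of the side chain. A racemic aryl α-chloroethyl ketone acts as an α-acyl cation (enolonium) equivalent and is joined to the ethyl carbanion of EtZnBr, so two normally nucleophilic carbons are coupled. The nickel/pybox coupling is enantioconvergent and sets the (R) centre.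
4. First bond: aryl–C(=O), by Friedel–Crafts acylation of 2-methylphloroglucinol with 2-chloropropanoyl chloride.
5. Rings: the benzene ring is bought intact, and no ring is formed.

Assumption: the SMILES is read as (R) at C2 of the 2-methylbutanoyl group and (E) at the C2=C3 alkene of the geranyl ether. Compounds 1, 2, 4, 8 and 10 are taken as catalogue chemicals.

**Route**

Step 1
Reactants: 1 2-methylbenzene-1,3,5-triol (2-methylphloroglucinol); 2 racemic 2-chloropropanoyl chloride
Product: 3 (±)-2-chloro-1-(2,4,6-trihydroxy-3-methylphenyl)propan-1-one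
Conditions: AlCl3 (3.5 equiv), CH2Cl2/MeNO2, 0 °C to 40 °C; then ice/1 M HCl
Reagents that add atoms: none
Why: Friedel–Crafts acylation: the two open ring positions of 1 are equivalent and the first acyl group deactivates the ring, so a single mono-ketone forms, the acidic medium keeps the ortho hydroxyls from displacing chloride, and the new C–Cl stereocentre is deliberately racemic because step 2 is stereoconvergent.

Step 2
Reactants: 3 (±)-2-chloro-1-(2,4,6-trihydroxy-3-methylphenyl)propan-1-one; 4 ethylzinc bromide
Product: 7 (2R)-2-methyl-1-(2,4,6-trihydroxy-3-methylphenyl)butan-1-one, via tris(trimethylsilyl) ether of the chloro ketone 5 (not isolated), via tris(trimethylsilyl) ether of the coupled ketone 6 (not isolated)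
Conditions: (a) BSA (4 equiv), THF, 50 °C, then evaporate under high vacuum; (b) NiCl2·glyme (10 mol %), (S,S)-i-Pr-pybox = 2,6-bis[(4S)-4-isopropyl-4,5-dihydrooxazol-2-yl]pyridine (13 mol %), EtZnBr (1.6 equiv), DMI/THF, 0 °C, 24 h; (c) 1 M citric acid, MeOH, rt
Reagents that add atoms: N,O-bis(trimethylsilyl)acetamide (BSA), CC(=N[Si](C)(C)C)O[Si](C)(C)C (its Me3Si groups stand in 5 and 6 only and are gone in 7)
Why: Proposed new method: the α-chloro ketone acts as an α-acyl cation (enolonium) equivalent, so the normally nucleophilic α-carbon is joined to the carbanionic ethyl carbon of 4; a monovalent nickel species abstracts chlorine from either enantiomer of 5 to give one planar α-acyl radical, the chiral divalent (pybox)Ni–Et complex captures it, and reductive elimination from trivalent nickel fixes the (R) centre (stereoconvergent); the (S,S) ligand is chosen because its antipode gives the (S) series (acyl > incoming alkyl > resident alkyl) in the closest known reaction type, the nickel/pybox-catalysed enantioconvergent Negishi alkylation of racemic α-bromo amides and arylation of racemic α-bromo ketones, and this sense is to be confirmed on the first run by chiral HPLC and optical rotation, the other antipode being equally available; transient O-silylation blocks 5-exo-tet closure of an ortho phenoxide onto C–Cl (benzofuran-3-one) and protonolysis of 4, and the weakly basic zinc reagent does not enolise the product.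

Step 3
Reactants: 7 (2R)-2-methyl-1-(2,4,6-trihydroxy-3-methylphenyl)butan-1-one; 8 geraniol, (2E)-3,7-dimethylocta-2,6-dien-1-ol
Product: 9 (2R)-1-{4-[(2E)-3,7-dimethylocta-2,6-dien-1-yloxy]-2,6-dihydroxy-3-methylphenyl}-2-methylbutan-1-one
Conditions: PPh3 (1.1 equiv), DIAD (1.1 equiv), THF, 0 °C to rt
Reagents that add atoms: none
Why: Mitsunobu etherification: the 4-OH, para to the only carbonyl, is the most acidic hydroxyl and the only one neither hydrogen-bonded to the ketone nor crowded by the sec-butyl group, the oxyphosphonium salt of the primary allylic alcohol is attacked by phenoxide oxygen in an SN2 step so the (E)-alkene stays and no C-geranylation occurs, and the near-neutral medium leaves the (R) centre untouched.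

Step 4
Reactants: 9 (2R)-1-{4-[(2E)-3,7-dimethylocta-2,6-dien-1-yloxy]-2,6-dihydroxy-3-methylphenyl}-2-methylbutan-1-one; 10 acetyl chloride
Product: 12 (2R)-1-{3-acetyl-4-[(2E)-3,7-dimethylocta-2,6-dien-1-yloxy]-2,6-dihydroxy-5-methylphenyl}-2-methylbutan-1-one (target), via bis(chloromagnesium) phenolate 11 (not isolated)
Conditions: i-PrMgCl (2.05 equiv), THF, 0 °C; solvent swap to toluene; AcCl (1.05 equiv), 0 °C to rt; cold 0.5 M HCl quench
Reagents that add atoms: isopropylmagnesium chloride, CC(C)[Mg]Cl (its MgCl units stand in 11 only)
Why: Metal-template ortho-acylation of a magnesium phenolate (a Friedel–Crafts-type C-acylation run without acid): acetyl chloride bound to the O6 magnesium is delivered through a six-membered transition state to C5, the only ring C–H (ortho to O6, para to O2), tautomerisation gives the doubly chelated diketone, the acid-labile geranyl ether never meets a strong Lewis or Brønsted acid, and the ketone of the bis-phenolate is a vinylogous carboxylate that does not enolise, so the (R) centre is kept.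

**Compound list**
1 | 2-methylbenzene-1,3,5-triol | Cc1c(O)cc(O)cc1O | starting material
2 | 2-chloropropanoyl chloride (racemic) | CC(Cl)C(=O)Cl | starting material
3 | (±)-2-chloro-1-(2,4,6-trihydroxy-3-methylphenyl)propan-1-one | CC(Cl)C(=O)c1c(O)cc(O)c(C)c1O | intermediate
4 | ethylzinc bromide | CC[Zn]Br | starting material
5 | (±)-2-chloro-1-[3-methyl-2,4,6-tris(trimethylsilyloxy)phenyl]propan-1-one | CC(Cl)C(=O)c1c(O[Si](C)(C)C)cc(O[Si](C)(C)C)c(C)c1O[Si](C)(C)C | intermediate
6 | (2R)-2-methyl-1-[3-methyl-2,4,6-tris(trimethylsilyloxy)phenyl]butan-1-one | CC[C@@H](C)C(=O)c1c(O[Si](C)(C)C)cc(O[Si](C)(C)C)c(C)c1O[Si](C)(C)C | intermediate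
7 | (2R)-2-methyl-1-(2,4,6-trihydroxy-3-methylphenyl)butan-1-one | CC[C@@H](C)C(=O)c1c(O)cc(O)c(C)c1O | intermediate
8 | geraniol, (2E)-3,7-dimethylocta-2,6-dien-1-ol | CC(C)=CCC/C(C)=C/CO | starting material
9 | (2R)-1-{4-[(2E)-3,7-dimethylocta-2,6-dien-1-yloxy]-2,6-dihydroxy-3-methylphenyl}-2-methylbutan-1-one | CC[C@@H](C)C(=O)c1c(O)c(C)c(OC/C=C(\C)CCC=C(C)C)cc1O | intermediate
10 | acetyl chloride | CC(=O)Cl | starting material
11 | bis(chloromagnesium) 2,6-phenolate of 9 | CC[C@@H](C)C(=O)c1c(O[Mg]Cl)c(C)c(OC/C=C(\C)CCC=C(C)C)cc1O[Mg]Cl | intermediate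
12 | (2R)-1-{3-acetyl-4-[(2E)-3,7-dimethylocta-2,6-dien-1-yloxy]-2,6-dihydroxy-5-methylphenyl}-2-methylbutan-1-one | CC[C@@H](C)C(=O)c1c(O)c(C)c(OC/C=C(\C)CCC=C(C)C)c(C(C)=O)c1O | target

**Totals**
Total step count: 4. Longest linear sequence: 4 (1 → 3 → 7 → 9 → 12).

**Three steps most likely to fail**

Step 2 is the riskiest.
- Alkylzinc reagents have not been paired with α-halo ketones in this type of coupling.
- Likely failures are reduction to the propanoyl ketone, benzofuran-3-one formation after loss of a silyl group, and low ee with the twisted, di-ortho-substituted aryl ketone.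
- The fallback keeps the same polarity-reversed bond but moves it to the ester level, where it is stereospecific. It sets out from 1, bypasses 3 to 6, and comes back at 7.
- Purchased tert-butyl (R)-lactate is treated with Tf2O and 2,6-lutidine (CH2Cl2, −78 °C to 0 °C). This gives tert-butyl (2R)-2-{[(trifluoromethyl)sulfonyl]oxy}propanoate F1.
- EtMgCl with catalytic ZnCl2 (THF, 0 °C) forms the zincate Et3ZnMgCl, which displaces the triflate by SN2 with clean inversion. The product is tert-butyl (2R)-2-methylbutanoate F2. The descriptor stays R because the priority order changes.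
- TFA in CH2Cl2 gives (2R)-2-methylbutanoic acid F3. This acid acylates 1 in BF3·OEt2 at 60 to 70 °C to give 7.

Step 4 is next.
- O-acetylation may outrun C-acylation, and magnesium halide could slowly cleave the geranyl ether once it sits ortho to the new acetyl group.
- The fallback builds the acetyl group in stages under basic or neutral conditions. It sets out from 9 and comes back at 12.
- Casnati–Skattebøl ortho-formylation (MgCl2, Et3N, paraformaldehyde, MeCN, 70 °C) gives 2-[(2E)-3,7-dimethylocta-2,6-dien-1-yloxy]-4,6-dihydroxy-3-methyl-5-[(2R)-2-methylbutanoyl]benzaldehyde F4.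
- MeMgBr (3.3 equiv, THF, −40 °C) adds only to the aldehyde, because the ketone flanked by two phenoxides is inert. This gives (2R)-1-{4-[(2E)-3,7-dimethylocta-2,6-dien-1-yloxy]-2,6-dihydroxy-3-(1-hydroxyethyl)-5-methylphenyl}-2-methylbutan-1-one F5 as both carbinol epimers.
- MnO2 in CH2Cl2 oxidises the benzylic alcohol to 12.

Step 3 is third.
- The non-chelated rotamer of an ortho hydroxyl may also react, which would give regioisomers or a bis-ether.
- The fallback drops the redox condensation for alkylation of a preformed mono-phenoxide. It sets out from 7 and 8 and comes back at 9.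
- Compound 8 is converted with PBr3 (Et2O, −10 °C) to geranyl bromide, (2E)-1-bromo-3,7-dimethylocta-2,6-diene F6.
- Compound 7 is treated with Cs2CO3 (0.55 equiv) in DMF at 0 °C, which forms only the most stable anion, the 4-phenoxide.
- The caesium counter-ion and the dipolar aprotic solvent favour O-alkylation over C-alkylation by F6, giving 9.

**Further compounds**
F1 | step 2 | tert-butyl (2R)-2-{[(trifluoromethyl)sulfonyl]oxy}propanoate | C[C@@H](OS(=O)(=O)C(F)(F)F)C(=O)OC(C)(C)C
F2 | step 2 | tert-butyl (2R)-2-methylbutanoate | CC[C@@H](C)C(=O)OC(C)(C)C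
F3 | step 2 | (2R)-2-methylbutanoic acid | CC[C@@H](C)C(=O)O
F4 | step 4 | 2-[(2E)-3,7-dimethylocta-2,6-dien-1-yloxy]-4,6-dihydroxy-3-methyl-5-[(2R)-2-methylbutanoyl]benzaldehyde | CC[C@@H](C)C(=O)c1c(O)c(C)c(OC/C=C(\C)CCC=C(C)C)c(C=O)c1O
F5 | step 4 | (2R)-1-{4-[(2E)-3,7-dimethylocta-2,6-dien-1-yloxy]-2,6-dihydroxy-3-(1-hydroxyethyl)-5-methylphenyl}-2-methylbutan-1-one, both carbinol epimers | CC[C@@H](C)C(=O)c1c(O)c(C)c(OC/C=C(\C)CCC=C(C)C)c(C(C)O)c1O
F6 | step 3 | geranyl bromide, (2E)-1-bromo-3,7-dimethylocta-2,6-diene | CC(C)=CCC/C(C)=C/CBr
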